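**Plan**

- Retrosynthesis: the C15 alcohol is taken back to a methyl ester and two ring alkenes (C1=C2, C6=C7) are added. C3–C4 and C5–C10 are then cut together, with C8–OH traded for C8–OMe, which opens both rings to an acyclic bromotetraene. That chain is cut at C6=C7 (olefination), C8–C9 (Ireland–Claisen, C1–O traded for C9–C8) and C1–C2 (alkynylation of a geranate-derived enal).
- Enabling feature: in ring A the only substituent, Br on C3, sits beside quaternary C4, so C4–C5 is a dienophile edge and C3–C2–C1–C10 a bromodiene. In ring B the tertiary carbinol C8 is joined to C4 through C5–C6–C7, so with a temporary C6=C7 bond, ionisation at C8 makes C4=C5 the electron-poor end of a pentadienyl cation and returns the charge to C8 for capture by water.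
- Forward: the chain is joined C1–C2, then C8–C9, then C6–C7; rings A and B close together in one step; the helper alkenes are then reduced and the ester is reduced last.
- Stereochemistry: the C1 carbinol comes from catalyst control; C9 from chirality transfer in the chair Claisen; C3, C5, C10 and C8 arise in the ring-forming step from C9 and from the E (C10=C1) and Z (C2=C3) alkene geometries.

Key step: step 12

Remark: locants C1–C20 follow labdane numbering of the target (ring A C1–C5 and C10, ring B C5–C10, C17 on C8, C18/C19 on C4, C20 on C10, side chain C11–C16); compounds 1, 4, 7, 17 and 18 are taken as commercial.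

**Step 1**
Reactants: 1 methyl (2E)-3,7-dimethylocta-2,6-dienoate (methyl geranate)
Product: 2 methyl (2E,6E)-8-hydroxy-3,7-dimethylocta-2,6-dienoate
Conditions: SeO2 (0.1 equiv), t-BuOOH (2 equiv), salicylic acid (0.1 equiv), CH2Cl2, 0 °C → rt
Reagents that add atoms: tert-butyl hydroperoxide, CC(C)(C)OO
Why: catalytic SeO2 allylic oxidation (ene reaction then [2,3] shift) should hydroxylate the E methyl group of the electron-rich distal alkene and leave the conjugated 2,3-alkene alone, with the 6E geometry kept and no stereocentre formed.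

**Step 2**
Reactants: 2 methyl (2E,6E)-8-hydroxy-3,7-dimethylocta-2,6-dienoate
Product: 3 methyl (2E,6E)-3,7-dimethyl-8-oxoocta-2,6-dienoate
Conditions: MnO2 (excess), CH2Cl2, rt
Reagents that add atoms: none
Why: chemoselective MnO2 oxidation of the primary allylic alcohol should give the E enal and also converge any aldehyde already formed in step 1.

**Step 3**
Reactants: 3 methyl (2E,6E)-3,7-dimethyl-8-oxoocta-2,6-dienoate; 4 ethynyltrimethylsilane
Product: 6 methyl (2E,6E,8S)-8-hydroxy-3,7-dimethyl-10-(trimethylsilyl)deca-2,6-dien-9-ynoate, via zinc acetylide 5 (not isolated)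
Conditions: Me2Zn (3 equiv), ProPhenol ligand (10 mol %, the enantiomer that gives 8S), Ph3P=O (20 mol %), toluene, 0 °C → rt; aq. NH4Cl
Reagents that add atoms: none
Why: catalytic enantioselective alkynylation of the α-substituted enal by the zinc–ProPhenol system should set the 8S carbinol (C1) by catalyst control of the aldehyde face, the methyl ester being inert to the organozinc.

**Step 4**
Reactants: 6 methyl (2E,6E,8S)-8-hydroxy-3,7-dimethyl-10-(trimethylsilyl)deca-2,6-dien-9-ynoate; 7 (2S)-2-methoxypropanoic acid
Product: 8 methyl (2E,6E,8S)-8-{[(2S)-2-methoxypropanoyl]oxy}-3,7-dimethyl-10-(trimethylsilyl)deca-2,6-dien-9-ynoate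
Conditions: DCC, DMAP (cat.), CH2Cl2, 0 °C → rt
Reagents that add atoms: none
Why: Steglich esterification of the secondary alcohol; the stereocentre of the acid is erased on enolisation in step 5, so its configuration is immaterial.

**Step 5**
Reactants: 8 methyl (2E,6E,8S)-8-{[(2S)-2-methoxypropanoyl]oxy}-3,7-dimethyl-10-(trimethylsilyl)deca-2,6-dien-9-ynoate
Product: 11 (2R,3S,4E)-2-methoxy-3-[(3E)-5-methoxy-3-methyl-5-oxopent-3-en-1-yl]-2,4-dimethyl-7-(trimethylsilyl)hept-4-en-6-ynoic acid, via silyl ketene acetal 9 (not isolated), via trimethylsilyl ester 10 (not isolated)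
Conditions: LiN(SiMe3)2, Me3SiCl, THF, −78 °C → 40 °C; then 1 M HCl
Reagents that add atoms: none
Why: Ireland–Claisen rearrangement in which the lithium-chelated Z enolate of the α-methoxy ester is trapped as 9 and rearranges through a chair with the alkynyl group equatorial, so that the C1–O chirality is transferred to the new stereocentre C9 (S) and the C10=C1 alkene forms E (C9 trans to C2); the ether carbon C8 forms as one diastereomer but is ionised in step 12, and the silylated alkyne terminus should block the competing propargylic shift.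

**Step 6**
Reactants: 11 (2R,3S,4E)-2-methoxy-3-[(3E)-5-methoxy-3-methyl-5-oxopent-3-en-1-yl]-2,4-dimethyl-7-(trimethylsilyl)hept-4-en-6-ynoic acid
Product: 13 methyl (2E,6S,7E)-6-[(2R)-1-hydroxy-2-methoxypropan-2-yl]-3,7-dimethyl-10-(trimethylsilyl)deca-2,7-dien-9-ynoate, via mixed carbonic anhydride 12 (not isolated)
Conditions: i-BuOCOCl, N-methylmorpholine, THF, −15 °C; then NaBH4, H2O, 0 °C
Reagents that add atoms: none
Why: activation of the hindered acid as a mixed anhydride and NaBH4 reduction should give the primary alcohol without touching the conjugated methyl ester, the alkenes or the alkynylsilane.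

**Step 7**
Reactants: 13 methyl (2E,6S,7E)-6-[(2R)-1-hydroxy-2-methoxypropan-2-yl]-3,7-dimethyl-10-(trimethylsilyl)deca-2,7-dien-9-ynoate
Product: 14 methyl (2E,6S,7E)-10-bromo-6-[(2R)-1-hydroxy-2-methoxypropan-2-yl]-3,7-dimethyldeca-2,7-dien-9-ynoate
Conditions: NBS, AgNO3 (10 mol %), acetone, rt, dark
Reagents that add atoms: N-bromosuccinimide, O=C1CCC(=O)N1Br
Why: silver-catalysed bromodesilylation should convert the alkynylsilane directly into the 1-bromoalkyne, the trisubstituted alkenes not competing with the silver acetylide pathway.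

**Step 8**
Reactants: 14 methyl (2E,6S,7E)-10-bromo-6-[(2R)-1-hydroxy-2-methoxypropan-2-yl]-3,7-dimethyldeca-2,7-dien-9-ynoate
Product: 15 methyl (2E,6S,7E,9Z)-10-bromo-6-[(2R)-1-hydroxy-2-methoxypropan-2-yl]-3,7-dimethyldeca-2,7,9-trienoate
Conditions: 2-nitrobenzenesulfonohydrazide, Et3N, THF/i-PrOH, rt
Reagents that add atoms: none
Why: diimide should deliver two hydrogens syn to the bromoalkyne far faster than to trisubstituted alkenes (cis reduction of a 1-haloalkyne), which gives the Z bromoalkene and hence the (1Z,3E)-bromodiene.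

**Step 9**
Reactants: 15 methyl (2E,6S,7E,9Z)-10-bromo-6-[(2R)-1-hydroxy-2-methoxypropan-2-yl]-3,7-dimethyldeca-2,7,9-trienoate
Product: 16 methyl (2E,6S,7E,9Z)-10-bromo-6-[(2R)-2-methoxy-1-oxopropan-2-yl]-3,7-dimethyldeca-2,7,9-trienoate
Conditions: Dess–Martin periodinane, CH2Cl2, 0 °C → rt
Reagents that add atoms: none
Why: Dess–Martin oxidation of the neopentyl-type primary alcohol; the aldehyde has no α-hydrogen, so it cannot epimerise.

**Step 10**
Reactants: 17 1-bromo-3-methylbut-2-ene; 18 triethyl phosphite
Product: 19 diethyl (3-methylbut-2-en-1-yl)phosphonate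
Conditions: neat, 130 °C, EtBr distilled off
Reagents that add atoms: none
Why: Michaelis–Arbuzov reaction of a primary allylic bromide.

**Step 11**
Reactants: 16 methyl (2E,6S,7E,9Z)-10-bromo-6-[(2R)-2-methoxy-1-oxopropan-2-yl]-3,7-dimethyldeca-2,7,9-trienoate; 19 diethyl (3-methylbut-2-en-1-yl)phosphonate
Product: 21 methyl (2E,6S,7E,9Z)-10-bromo-6-[(2S,3E)-2-methoxy-6-methylhepta-3,5-dien-2-yl]-3,7-dimethyldeca-2,7,9-trienoate, via lithiated phosphonate 20 (not isolated)
Conditions: 19, n-BuLi, THF, −78 °C; then 16, DMPU, −78 °C → rt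
Reagents that add atoms: none
Why: Horner–Wadsworth–Emmons olefination of the non-enolisable aldehyde by α-attack of the allylic phosphonate carbanion should give the E diene; the geometry of this C6=C7 bond is of no consequence because it becomes a freely rotating bond of the cation in step 12.

**Step 12**
Reactants: 21 methyl (2E,6S,7E,9Z)-10-bromo-6-[(2S,3E)-2-methoxy-6-methylhepta-3,5-dien-2-yl]-3,7-dimethyldeca-2,7,9-trienoate
Product: 24 methyl (2E)-5-[(1S,2S,4aS,6R,8aR)-6-bromo-2-hydroxy-2,5,5,8a-tetramethyl-1,2,4a,5,6,8a-hexahydronaphthalen-1-yl]-3-methylpent-2-enoate, via pentadienyl cation 22 (not isolated), via bicyclic allyl cation 23 (not isolated)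
Conditions: (PhO)2P(O)OH (10 mol %), H2O (10 equiv), (CF3)2CHOH/CH2Cl2 (1:3), −30 → 0 °C; aq. NaHCO3
Reagents that add atoms: water, O
Why: Proposed new method: protonation of the tertiary, doubly allylic C8–OMe of 21 expels methanol and gives the C4–C8 pentadienyl cation 22 (rotation about its weakly π-bonded C6–C7 bond lets it reach the cisoid form), the bromodiene then adds across the electron-poor C4=C5 end in an asynchronous [4+2] (C3–C4 ahead of C5–C10), and the charge, now the ring B allyl cation 23 (C6–C7–C8), is captured by water at its tertiary end C8. The closest known reaction type is the acid-induced ionic Diels–Alder reaction of allyl cations with 1,3-dienes, which tolerates fully substituted bond termini and cis-substituted dienes; the vinylogous pentadienyl variant with return of water is argued from the same polarity, since each C–C bond joins a cation terminus to a diene terminus and leaves a better stabilised allyl cation. Ring A closes as the cyclohexene of the cycloaddition and ring B through the four-atom tether C6–C9 in its anti (exo) orientation, the arrangement of the crossed conformer of an E,E-cyclodecadienyl cation, which gives the trans ring fusion. C10 and C3 follow from the diene geometry (C9 outside and the C20 methyl inside at the E C10=C1 bond, Br inside at the Z C2=C3 bond, so suprafacial addition puts Br cis to C20), and C5 follows from the exo tether (H5 endo, hence anti to C20). The existing stereocentre C9 selects the diene face, because the tether holds C9–H near the plane of C10=C1 towards the incoming C5 and the C11 chain anti to the forming C5–C10 bond (equatorial on ring B), and C8 is set last by attack of water anti to the axial C20 methyl. The step needs periselectivity and chemoselectivity: the geminal methyls on C4 disfavour the doubly cisoid cation needed for electrocyclisation, the conjugated ester makes C13=C14 non-nucleophilic, the E geometry at C10=C1 keeps C3 out of reach of C8, and capture of 22 by water is reversible whereas 24, a simple tertiary allylic alcohol, ionises far more slowly.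

**Step 13**
Reactants: 24 methyl (2E)-5-[(1S,2S,4aS,6R,8aR)-6-bromo-2-hydroxy-2,5,5,8a-tetramethyl-1,2,4a,5,6,8a-hexahydronaphthalen-1-yl]-3-methylpent-2-enoate
Product: 25 methyl (2E)-5-[(1S,2S,4aS,6R,8aR)-6-bromo-2-hydroxy-2,5,5,8a-tetramethyldecahydronaphthalen-1-yl]-3-methylpent-2-enoate
Conditions: 2-nitrobenzenesulfonohydrazide (excess, in portions), Et3N, CH2Cl2, rt
Reagents that add atoms: none
Why: diimide should reduce the two cis-disubstituted ring alkenes (the helper unsaturation at C1=C2 and C6=C7) by concerted syn hydrogen transfer and spare the trisubstituted conjugated ester, the C–Br bond and the tertiary alcohol, no stereocentre being touched.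

**Step 14**
Reactants: 25 methyl (2E)-5-[(1S,2S,4aS,6R,8aR)-6-bromo-2-hydroxy-2,5,5,8a-tetramethyldecahydronaphthalen-1-yl]-3-methylpent-2-enoate
Product: 26 (1S,2S,4aS,6R,8aR)-6-bromo-1-[(3E)-5-hydroxy-3-methylpent-3-en-1-yl]-2,5,5,8a-tetramethyldecahydronaphthalen-2-ol (CNP0176777.2)
Conditions: i-Bu2AlH (3.5 equiv), CH2Cl2, −78 °C; aq. potassium sodium tartrate
Reagents that add atoms: none
Why: low-temperature i-Bu2AlH reduction of the conjugated ester should give the E allylic alcohol and leave the hindered equatorial secondary bromide and the tertiary alcohol untouched.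

**Compound list**

1 | methyl (2E)-3,7-dimethylocta-2,6-dienoate (methyl geranate) | COC(=O)/C=C(\C)CCC=C(C)C | starting material
2 | methyl (2E,6E)-8-hydroxy-3,7-dimethylocta-2,6-dienoate | COC(=O)/C=C(\C)CC/C=C(\C)CO | intermediate
3 | methyl (2E,6E)-3,7-dimethyl-8-oxoocta-2,6-dienoate | COC(=O)/C=C(\C)CC/C=C(\C)C=O | intermediate
4 | ethynyltrimethylsilane | C#C[Si](C)(C)C | starting material
5 | methyl[(trimethylsilyl)ethynyl]zinc (zinc acetylide) | C[Zn]C#C[Si](C)(C)C | intermediate (not isolated)
6 | methyl (2E,6E,8S)-8-hydroxy-3,7-dimethyl-10-(trimethylsilyl)deca-2,6-dien-9-ynoate | COC(=O)/C=C(\C)CC/C=C(\C)[C@H](O)C#C[Si](C)(C)C | intermediate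
7 | (2S)-2-methoxypropanoic acid | C[C@H](OC)C(=O)O | starting material
8 | methyl (2E,6E,8S)-8-{[(2S)-2-methoxypropanoyl]oxy}-3,7-dimethyl-10-(trimethylsilyl)deca-2,6-dien-9-ynoate | COC(=O)/C=C(\C)CC/C=C(\C)[C@H](OC(=O)[C@H](C)OC)C#C[Si](C)(C)C | intermediate
9 | methyl (2E,6E,8S)-8-{[(1Z)-2-methoxy-1-(trimethylsilyloxy)prop-1-en-1-yl]oxy}-3,7-dimethyl-10-(trimethylsilyl)deca-2,6-dien-9-ynoate (silyl ketene acetal) | COC(=O)/C=C(\C)CC/C=C(\C)[C@H](O/C(O[Si](C)(C)C)=C(\C)OC)C#C[Si](C)(C)C | intermediate (not isolated)
10 | trimethylsilyl ester of acid 11 | C[Si](C)(C)OC(=O)[C@](C)(OC)[C@@H](CC/C(C)=C/C(=O)OC)/C(C)=C/C#C[Si](C)(C)C | intermediate (not isolated)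
11 | (2R,3S,4E)-2-methoxy-3-[(3E)-5-methoxy-3-methyl-5-oxopent-3-en-1-yl]-2,4-dimethyl-7-(trimethylsilyl)hept-4-en-6-ynoic acid | OC(=O)[C@](C)(OC)[C@@H](CC/C(C)=C/C(=O)OC)/C(C)=C/C#C[Si](C)(C)C | intermediate
12 | isobutyl carbonic mixed anhydride of acid 11 | CC(C)COC(=O)OC(=O)[C@](C)(OC)[C@@H](CC/C(C)=C/C(=O)OC)/C(C)=C/C#C[Si](C)(C)C | intermediate (not isolated)
13 | methyl (2E,6S,7E)-6-[(2R)-1-hydroxy-2-methoxypropan-2-yl]-3,7-dimethyl-10-(trimethylsilyl)deca-2,7-dien-9-ynoate | OC[C@](C)(OC)[C@@H](CC/C(C)=C/C(=O)OC)/C(C)=C/C#C[Si](C)(C)C | intermediate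
14 | methyl (2E,6S,7E)-10-bromo-6-[(2R)-1-hydroxy-2-methoxypropan-2-yl]-3,7-dimethyldeca-2,7-dien-9-ynoate | OC[C@](C)(OC)[C@@H](CC/C(C)=C/C(=O)OC)/C(C)=C/C#CBr | intermediate
15 | methyl (2E,6S,7E,9Z)-10-bromo-6-[(2R)-1-hydroxy-2-methoxypropan-2-yl]-3,7-dimethyldeca-2,7,9-trienoate | OC[C@](C)(OC)[C@@H](CC/C(C)=C/C(=O)OC)/C(C)=C/C=C\Br | intermediate
16 | methyl (2E,6S,7E,9Z)-10-bromo-6-[(2R)-2-methoxy-1-oxopropan-2-yl]-3,7-dimethyldeca-2,7,9-trienoate | O=C[C@](C)(OC)[C@@H](CC/C(C)=C/C(=O)OC)/C(C)=C/C=C\Br | intermediate
17 | 1-bromo-3-methylbut-2-ene | CC(C)=CCBr | starting material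
18 | triethyl phosphite | CCOP(OCC)OCC | starting material
19 | diethyl (3-methylbut-2-en-1-yl)phosphonate | CCOP(=O)(CC=C(C)C)OCC | intermediate
20 | α-lithio derivative of phosphonate 19 | [Li]C(C=C(C)C)P(=O)(OCC)OCC | intermediate (not isolated)
21 | methyl (2E,6S,7E,9Z)-10-bromo-6-[(2S,3E)-2-methoxy-6-methylhepta-3,5-dien-2-yl]-3,7-dimethyldeca-2,7,9-trienoate | CC(C)=C/C=C/[C@](C)(OC)[C@@H](CC/C(C)=C/C(=O)OC)/C(C)=C/C=C\Br | intermediate
22 | pentadienyl cation formed from 21 by loss of methoxide (charge spread over C4, C6 and C8; drawn at C8) | CC(C)=C/C=C/[C+](C)[C@@H](CC/C(C)=C/C(=O)OC)/C(C)=C/C=C\Br | intermediate (not isolated)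
23 | bicyclic ring B allyl cation (charge spread over C6 and C8; drawn at C8) | COC(=O)/C=C(\C)CC[C@H]1[C@]2(C)C=C[C@@H](Br)C(C)(C)[C@H]2C=C[C+]1C | intermediate (not isolated)
24 | methyl (2E)-5-[(1S,2S,4aS,6R,8aR)-6-bromo-2-hydroxy-2,5,5,8a-tetramethyl-1,2,4a,5,6,8a-hexahydronaphthalen-1-yl]-3-methylpent-2-enoate | COC(=O)/C=C(\C)CC[C@H]1[C@]2(C)C=C[C@@H](Br)C(C)(C)[C@H]2C=C[C@]1(C)O | intermediate
25 | methyl (2E)-5-[(1S,2S,4aS,6R,8aR)-6-bromo-2-hydroxy-2,5,5,8a-tetramethyldecahydronaphthalen-1-yl]-3-methylpent-2-enoate | COC(=O)/C=C(\C)CC[C@H]1[C@]2(C)CC[C@@H](Br)C(C)(C)[C@H]2CC[C@]1(C)O | intermediate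
26 | (1S,2S,4aS,6R,8aR)-6-bromo-1-[(3E)-5-hydroxy-3-methylpent-3-en-1-yl]-2,5,5,8a-tetramethyldecahydronaphthalen-2-ol (CNP0176777.2) | OC/C=C(\C)CC[C@H]1[C@]2(C)CC[C@@H](Br)C(C)(C)[C@H]2CC[C@]1(C)O | target

**Step count and risks**

Total step count: 14. Longest linear sequence: 13 (steps 1–9 and 11–14).

Steps most likely to fail:

Step 12 (Proposed new method). Cation 22 may be diverted by elimination to polyenes, by electrocyclisation, or by attack of the diene at the wrong cation terminus. The cycloaddition may also show poor control of ring fusion or of the diene face, the latter because the equatorial C11 chain is nearly eclipsed with the C17 methyl on the planar C8 terminus. The allylic bromide or alcohol of the product may re-ionise. As a fallback the two bonds would be made without a carbocation. Setting out from 21, a photoinduced electron-transfer (radical cation) intramolecular Diels–Alder reaction, a known reaction type for hindered electron-rich dienes (2,4,6-triphenylpyrylium tetrafluoroborate, CH2Cl2, visible light, rt), should give methyl (2E)-5-[(1S,2S,4aS,6R,8aR)-6-bromo-2-methoxy-2,5,5,8a-tetramethyl-1,2,4a,5,6,8a-hexahydronaphthalen-1-yl]-3-methylpent-2-enoate F1, in which C8 keeps the configuration set in step 5. Solvolysis of this tertiary allylic methyl ether (dilute aqueous HClO4, THF, 0 °C) would exchange OMe for OH, and the route is rejoined at 24.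

Step 13. The reduction may stall on the two hindered ring alkenes, and long exposure may erode the allylic bromide by substitution or elimination. As a fallback, hydrogen would be delivered by homogeneous catalysis: 24, H2 (1 atm), RhCl(PPh3)3, benzene, rt, a catalyst that should hydrogenate cis-disubstituted alkenes well before a trisubstituted conjugated ester. This leads from 24 directly to 25 and no new compound arises on the way (F0).

Step 11. The olefination may stall at the β-hydroxyphosphonate stage on the hindered aldehyde, or the basic carbanion may eliminate HBr from the Z-bromoalkene. As a fallback the diene would be built by cross-coupling. From 16, Takai iodo-olefination (CHI3, CrCl2, THF, 0 °C) should give methyl (2E,6S,7E,9Z)-10-bromo-6-[(2R,3E)-4-iodo-2-methoxybut-3-en-2-yl]-3,7-dimethyldeca-2,7,9-trienoate F2. Suzuki–Miyaura coupling of F2 with 4,4,5,5-tetramethyl-2-(2-methylprop-1-en-1-yl)-1,3,2-dioxaborolane (Pd(PPh3)4, K3PO4, THF/H2O, rt), in which the C–I bond should react before the C–Br bond, would return to the route at 21.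

**Further compounds**

F1 | step 12 | methyl (2E)-5-[(1S,2S,4aS,6R,8aR)-6-bromo-2-methoxy-2,5,5,8a-tetramethyl-1,2,4a,5,6,8a-hexahydronaphthalen-1-yl]-3-methylpent-2-enoate | COC(=O)/C=C(\C)CC[C@H]1[C@]2(C)C=C[C@@H](Br)C(C)(C)[C@H]2C=C[C@]1(C)OC
F0 | step 13 | none | none
F2 | step 11 | methyl (2E,6S,7E,9Z)-10-bromo-6-[(2R,3E)-4-iodo-2-methoxybut-3-en-2-yl]-3,7-dimethyldeca-2,7,9-trienoate | I/C=C/[C@](C)(OC)[C@@H](CC/C(C)=C/C(=O)OC)/C(C)=C/C=C\Br
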